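TBS = tert-butyldimethylsilyl; TBSO = tert-butyldimethylsilyloxy. Ring B is the benzo ring of the dihydrobenzofuran, ring C the dihydrofuran ring, ring A the 2,4-dioxygenated ring of the C3 aroyl group, ring D the 4-oxygenated phenyl ring on C2, and ring E the 2,4-dioxygenated ring of the enone.

## Structural features

The target is a 2,3-dihydrobenzofuran (ring B fused to ring C) with a 4-hydroxyphenyl group on C2, a hydroxyl and a 2,4-dihydroxybenzoyl group on C3, and at C5 an (E)-enone chain ending in a second 2,4-dihydroxyphenyl ketone, so that ring B is the β-aryl end of a 2'-hydroxychalcone. The two stereocentres are adjacent: C2 (S) is a benzylic ether CH, and C3 (S) is a fully substituted carbinol bound to C3a of ring B, to C2 and to the aroyl carbonyl, with the hydroxyl cis to the ring D aryl group and the aroyl group trans to it. The fragile points are these: the tertiary α-hydroxy ketone can lose water across C2–C3 under acid to give an aromatic benzofuran, or undergo α-ketol shifts under base; the C2–O1 bond is a benzyl aryl ether para to a phenol and can open through a quinone methide once that phenol is deprotonated; the 2'-hydroxychalcone can close to a flavanone or isomerise in light; and there are five oxidisable phenols. C2 and C3 are the only sp3 carbons, so nearly all the work is aryl–carbon bond formation. The real difficulty is to create the oxygenated quaternary centre C3 next to C2 with relative and absolute control, and then to reach the free pentaphenol without acid or strong base. The key step exploits the fact that C3 is a carbinol carbon attached to ring B and to a second carbonyl, while C2 is a CH on the ether oxygen ortho to it on the same ring. This 1,5-relationship (C3, C3a, C7a, O1, C2) is the mark of δ-hydrogen abstraction by an ortho-benzyloxyaryl ketone, and the second carbonyl makes the chromophore a 1,2-dione that absorbs visible light. An excited 1,2-dione can abstract with either oxygen, so an ortho substituent on ring A with a C–H bond in the δ position (a methoxymethyl ether, for example) would compete with the benzylic CH2. Silyl ethers have no such bond and come off at the end with buffered fluoride, so all phenols are carried as TBS ethers.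

## Logic of the disconnections

**25 to 24.** The five O–Si bonds are added in the backward sense. Free phenols would interfere with every metal-mediated step, and 25 tolerates neither acid (dehydration to the benzofuran) nor phenoxide formation (opening of ring C at C2, flavanone closure). The skeleton is not simplified, but every earlier intermediate becomes non-ionisable. The forward step must cleave five aryl silyl ethers with a fluoride source that releases neutral phenols.

**24 to 18 and 23.** The bond between the enone carbonyl carbon and ring E is cut. It is the one C–C bond that can be made after the key step under neutral conditions. Ring E and two of the five oxygens are removed, and what remains is a cinnamic acid derivative. The forward coupling must tolerate an aryl ketone and a free tertiary alcohol and must leave the conjugated double bond alone, which points to a base-free thioester–boronic acid coupling.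

**18 to 17.** The C–S bond is cut; this is activation only. The forward step must acylate the thiol without adding it to the double bond and without touching the hindered C3 hydroxyl.

**17 to 15, and 15 to 14.** The C2–C3 bond is cut. Ring C opens, both stereocentres vanish, and the hydroxy ketone becomes an achiral 1,2-dione with an ortho benzyl ether. This is the largest simplification in the route. The forward step must choose one of two enantiotopic benzylic hydrogens, close the biradical with the ring D aryl group away from the aroyl group, and use only the carbonyl on ring B. The first demand is put on the crystal lattice of the ammonium carboxylate 15. The last is met in the design of 14, in which the ring A oxygen ortho to the dione is a silyl ether with no δ C–H bond. The carboxylic acid of 14 serves both as the handle for the chiral counter-ion and as the future enone carbonyl.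

**14 to 12 and 13.** The bond between C5 of ring B and the vinyl carbon is cut. Leaving the alkene out until the dione exists lets the dione be made with an oxidant that would destroy a cinnamate, and the acid needs no protecting group. The forward step must be a Heck reaction on an aryl bromide para to an ether oxygen that spares the dione and the silyl ethers.

**12 to 11.** The two carbonyl oxygens are removed, giving a diarylalkyne. The two aryl halves can then be joined by a catalytic coupling. The forward oxidant must not be a π-acid, because both alkyne carbons carry an ortho oxygen that could close to a benzofuran.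

**11 to 10 and 5.** The C(sp)–C(aryl) bond on ring B is cut. The coupling must take the iodide and leave the bromide, which the difference in oxidative addition rates secures at room temperature.

**10 to 9 and 8.** The O–CH2 bond is cut. Using the benzylic alcohol directly avoids the unstable 4-oxybenzyl halide. The forward step needs an acidic phenol, which the ortho-iodophenol is.

**Building blocks.** 8 goes back through 7 to 6 (silylation, hydride reduction). 5 goes back through 3 and 2 to 1 (silylation, then one-carbon homologation of the aldehyde under aprotic conditions, since carbonate in methanol would strip the aryl silyl ethers). 23 goes back through 20 to 19 (silylation, bromine–lithium exchange and borylation).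

## Other disconnections considered

**Alternative 1:** The cut runs through C2–C3 and C7a–O1, so ring C is assembled from a ring B mandelate equivalent and a ring D aldehyde.

- Forward key step: the lithium enolate of the cis-dioxolanone A1 (LiN(i-Pr)2, THF, −78 °C) should add to aldehyde A2 on the face away from the tert-butyl group. On warming, the aldolate should displace the fluoride para to the nitrile and give the spiro compound A3, (2R,4S,2'S) as drawn.
- In favour: the configuration of C3 is dictated by the acetal centre through a planar enolate, a principle with a long record for 5-aryl dioxolanones. Two bonds and the ring form in one flask in ordinary glassware, and the nitrile makes substitution at C7a easy.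
- Against: only the enolate face is controlled. The face of A2 is not, so the C2 configuration depends on a reversible aldol step with one aldolate closing faster, which cannot be counted on. A1 must be made as a single enantiomer and a single acetal diastereomer. A3 carries two placeholders: a lactone that must become the ring A aryl ketone by arylation in the presence of a nitrile, and a nitrile that must become the three-carbon enone by reduction and base-mediated condensation next to a base-sensitive α-hydroxy ketone.
- Comparison: on structure it is weaker, because 17 already holds the aroyl group and the full three-carbon arm at the right oxidation level. On mechanism it is the better plan for the absolute configuration at C3 and for scale, and the weaker one for C2. On step economy it is about equal up to the key step and longer after it.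

**Alternative 2:** The cut runs through C3–C3a and C2–O1, which divides the target into two identical 4-hydroxychalcone units, probably the way the plant assembles it.

- Forward key step: Ag2O (or a laccase with O2) should oxidise chalcone A4 to its phenoxyl radical. Two radicals should join between the carbon α to the ketone of one and the carbon ortho to the phenol of the other, and the phenol should then add to the quinone methide to give the trans-dihydrobenzofuran A5.
- In favour: A4 is one condensation from commercial materials. One step makes ring C, both of its bonds and the whole carbon skeleton, enone arm and aroyl group included. In step count this is by far the shortest plan and clearly better than the chosen one. The trans relation of aryl and aroyl groups expected from thermodynamic closure is the relation required.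
- Against: A5 lacks the C3 hydroxyl. Its C3–H must be replaced by OH on the hindered face cis to the ring D aryl group, through an enolate that has the ring oxygen as a β-leaving group and can open ring C. The coupling is not regioselective by nature (the α-carbon can also join oxygen or another α-carbon), so low conversion to A5 must be expected. A5 is racemic and nothing in the reagents controls absolute configuration, so a resolution would end the route.
- Descriptor: A5 as drawn is (2R,3R). The spatial arrangement at C2 is that of the target, but with hydrogen on C3 the ring D carbon outranks C3 and the descriptor changes.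
- Comparison: on structure it matches the hidden symmetry of the target better. On mechanism it is equal for the relative configuration of C2 and the aroyl group, but it has no answer for the C3 oxygen or for the enantiomer, which the chosen key step addresses together. On step economy it is better, which would not outweigh an unselective hydroxylation and a late resolution.

**Alternative 3:** The cut runs through C3–C3a and C7a–O1, so ring B is delivered as a 1,2-difunctional arene onto a preformed C2–C3 unit.

- Forward key step: the hydroxyl of the (S)-α-hydroxy ketone A6 is first converted to its magnesium alkoxide. The ortho-fluoroaryl Grignard reagent A7 should add to the chelated ketone from the side of the C2 hydrogen, and after addition of KOt-Bu and warming the C2 alkoxide should displace fluoride to give A8.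
- In favour: both stereocentres rest on established principles, C2 from the enantiopure carbinol and C3 from chelation control, and the chelate model predicts the required cis relation of hydroxyl and ring D aryl group. In reliability of stereochemical prediction this plan is better than the chosen one. The dithiane leaves only one ketone in the substrate, and the ring closure is activated by the para nitrile.
- Against: the ketone of A6 sits next to a fully substituted dithiane carbon bearing an ortho-substituted aryl ring, so aryl Grignard addition should be slow. A7 must be kept cold, because it can lose magnesium fluoride to give an aryne and can attack its own nitrile. The stereocentre of A6 is benzylic and α to a ketone, so it is open to epimerisation and α-ketol shift under base. After A8 the nitrile must still become the enone, and the dithiane must be removed in the presence of electron-rich rings and an enone.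
- Comparison: on structure it is equal in convergence (three aryl pieces) but uses two masked functions where the chosen plan uses none. On mechanism it is a two-electron sequence that is easier to scale, but its decisive step asks a hindered ketone and an unstable organometallic to meet, whereas the photochemical step is intramolecular. On step economy it should be longer, because A6 needs its own asymmetric synthesis and the end game needs four or more operations.

Key step: step 11

Assumption 1: the sense of induction by a chiral lattice cannot be predicted; the enantiomer of 1-phenylethylamine whose crystalline salt gives 17 is used in step 10.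
Assumption 2: 4-bromo-2-iodophenol, 4-bromoresorcinol, the two hydroxybenzaldehydes and acrylic acid are taken as commercial; compounds 12, 14 and 15 are handled with exclusion of light.

## Route

Step 1
Reactants: 1 2,4-dihydroxybenzaldehyde
Product: 2 2,4-bis(TBSO)benzaldehyde
Conditions: TBSCl (2.4 equiv), imidazole, DMF, 0 °C to rt
Reagents that add atoms: tert-butyldimethylsilyl chloride, CC(C)(C)[Si](C)(C)Cl
Why: Silyl ether formation at both phenols; the hydrogen-bonded 2-OH is slower but is silylated by excess reagent in DMF.

Step 2
Reactants: 2 2,4-bis(TBSO)benzaldehyde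
Product: 3 1-(2,2-dibromovinyl)-2,4-bis(TBSO)benzene
Conditions: CBr4, PPh3, CH2Cl2, 0 °C
Reagents that add atoms: carbon tetrabromide, BrC(Br)(Br)Br
Why: Ramirez dibromo-olefination (first half of the Corey–Fuchs sequence); it is a Wittig-type process, so no alkoxide forms next to the ortho silyl ether and silyl migration has no opening.

Step 3
Reactants: 3 1-(2,2-dibromovinyl)-2,4-bis(TBSO)benzene
Product: 5 1-ethynyl-2,4-bis(TBSO)benzene, via lithium acetylide 4 (not isolated)
Conditions: n-BuLi (2.1 equiv), THF, −78 °C; aq. NH4Cl
Reagents that add atoms: none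
Why: Bromine–lithium exchange, Fritsch–Buttenberg–Wiechell rearrangement and deprotonation give the acetylide, which is protonated on work-up (second half of Corey–Fuchs); the aprotic medium keeps the aryl silyl ethers, which carbonate in methanol would endanger.

Step 4
Reactants: 6 4-hydroxybenzaldehyde
Product: 7 4-(TBSO)benzaldehyde
Conditions: TBSCl, imidazole, DMF, rt
Reagents that add atoms: tert-butyldimethylsilyl chloride, CC(C)(C)[Si](C)(C)Cl
Why: Routine phenol silylation.

Step 5
Reactants: 7 4-(TBSO)benzaldehyde
Product: 8 [4-(TBSO)phenyl]methanol
Conditions: NaBH4, THF/MeOH, 0 °C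
Reagents that add atoms: none
Why: Hydride reduction of the aldehyde; short reaction time at 0 °C keeps the aryl silyl ether intact.

Step 6
Reactants: 9 4-bromo-2-iodophenol; 8 [4-(TBSO)phenyl]methanol
Product: 10 4-bromo-1-{[4-(TBSO)benzyl]oxy}-2-iodobenzene
Conditions: PPh3, DIAD, THF, 0 °C to rt
Reagents that add atoms: none
Why: Mitsunobu etherification; the acidic ortho-iodophenol is a good pronucleophile, and using the benzylic alcohol directly avoids the unstable 4-oxybenzyl halide.

Step 7
Reactants: 10 4-bromo-1-{[4-(TBSO)benzyl]oxy}-2-iodobenzene; 5 1-ethynyl-2,4-bis(TBSO)benzene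
Product: 11 4-bromo-2-{[2,4-bis(TBSO)phenyl]ethynyl}-1-{[4-(TBSO)benzyl]oxy}benzene
Conditions: PdCl2(PPh3)2 (2 mol%), CuI (4 mol%), Et3N/THF, rt, degassed
Reagents that add atoms: none
Why: Sonogashira coupling; oxidative addition of zerovalent palladium to the C–I bond is far faster than to C–Br at room temperature, so the bromide is kept for step 9.

Step 8
Reactants: 11 4-bromo-2-{[2,4-bis(TBSO)phenyl]ethynyl}-1-{[4-(TBSO)benzyl]oxy}benzene
Product: 12 1-(5-bromo-2-{[4-(TBSO)benzyl]oxy}phenyl)-2-[2,4-bis(TBSO)phenyl]ethane-1,2-dione
Conditions: KMnO4, NaHCO3, MgSO4, acetone/H2O (CH2Cl2 as cosolvent), 0 °C to rt; dark from here on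
Reagents that add atoms: potassium permanganate, [K+].[O-][Mn](=O)(=O)=O
Why: Buffered permanganate oxidation of a diarylalkyne to the benzil through a cyclic manganate ester; the oxidant is not a π-acid, so neither ortho oxygen is drawn into benzofuran formation, and no alkene is present yet.

Step 9
Reactants: 12 1-(5-bromo-2-{[4-(TBSO)benzyl]oxy}phenyl)-2-[2,4-bis(TBSO)phenyl]ethane-1,2-dione; 13 acrylic acid
Product: 14 (E)-3-[3-{2-[2,4-bis(TBSO)phenyl]-2-oxoacetyl}-4-{[4-(TBSO)benzyl]oxy}phenyl]acrylic acid
Conditions: Pd(OAc)2 (5 mol%), P(o-tol)3 (10 mol%), Et3N, MeCN, 85 °C, dark; aq. citric acid work-up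
Reagents that add atoms: none
Why: Mizoroki–Heck reaction with free acrylic acid; syn insertion and syn β-hydride elimination give the E alkene, and the acid is obtained without an ester protecting group. Aryl 1,2-diones are compatible with these phosphine/amine conditions.

Step 10
Reactants: 14 (E)-3-[3-{2-[2,4-bis(TBSO)phenyl]-2-oxoacetyl}-4-{[4-(TBSO)benzyl]oxy}phenyl]acrylic acid
Product: 15 1-phenylethylammonium (E)-3-[3-{2-[2,4-bis(TBSO)phenyl]-2-oxoacetyl}-4-{[4-(TBSO)benzyl]oxy}phenyl]acrylate
Conditions: 1-phenylethylamine (1.0 equiv, enantiomer chosen for the (2S,3S) product of step 11), EtOAc, rt; slow crystallisation with heptane, dark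
Reagents that add atoms: 1-phenylethylamine, CC(N)c1ccccc1
Why: Acid–base salt formation; the enantiopure cation forces a chiral space group, and exactly one equivalent is used so that no free amine remains to reduce the excited dione.

Step 11
Reactants: 15 1-phenylethylammonium (E)-3-[3-{2-[2,4-bis(TBSO)phenyl]-2-oxoacetyl}-4-{[4-(TBSO)benzyl]oxy}phenyl]acrylate
Product: 17 (E)-3-[(2S,3S)-3-[2,4-bis(TBSO)benzoyl]-3-hydroxy-2-[4-(TBSO)phenyl]-2,3-dihydrobenzofuran-5-yl]acrylic acid, via 1-phenylethylammonium salt of the cyclised acid 16 (not isolated)
Conditions: powdered crystals of 15 as a thin layer between glass plates, 420 nm LED, 0 °C, Ar; then EtOAc/aq. citric acid, 0 °C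
Reagents that add atoms: none
Why: Proposed new method: excitation of the n,π* band of the 1,2-dione gives a triplet in which the oxygen of the carbonyl on ring B takes one benzylic hydrogen of the OCH2Ar group through a seven-membered transition state, leaving a 1,5-biradical made of a ketyl centre (stabilised by ring B and the second carbonyl) and an α-aryloxybenzyl centre (stabilised by oxygen and the 4-silyloxyphenyl ring). Combination of the two radical ends forms C2–C3 and closes the five-membered ring C; this is a biradical collapse and not a polar cyclisation, and cleavage is excluded because a 1,5-biradical has no bond between its termini to break. The closest known reactions are the solution Norrish–Yang cyclisation of ortho-benzyloxyphenyl ketones and glyoxylates to cis-3-hydroxy-2-aryl-2,3-dihydrobenzofurans, and solid-state Norrish–Yang reactions of carboxylic acids made enantioselective by crystallisation with an enantiopure amine; their combination on this substrate class is the untested part. The relative configuration at C3 should follow from closure with the ring D aryl group turned away from the aroyl group, which places hydroxyl and 2-aryl cis. The absolute configuration of both centres should follow from the lattice: the dione anion is frozen in one twisted conformation, only one of the two enantiotopic benzylic hydrogens lies near the abstracting oxygen, and closure occurs with least motion. Site selectivity between the two carbonyl groups is secured by the substrate, because the silyl ether ortho to the ring A carbonyl offers no C–H bond in the δ position. Chemoselectivity is secured by the wavelength, since neither the cinnamate nor the product ketone absorbs at 420 nm, and by protonation of the amine, which blocks electron transfer to the excited dione.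

Step 12
Reactants: 17 (E)-3-[(2S,3S)-3-[2,4-bis(TBSO)benzoyl]-3-hydroxy-2-[4-(TBSO)phenyl]-2,3-dihydrobenzofuran-5-yl]acrylic acid
Product: 18 S-ethyl (E)-3-[(2S,3S)-3-[2,4-bis(TBSO)benzoyl]-3-hydroxy-2-[4-(TBSO)phenyl]-2,3-dihydrobenzofuran-5-yl]prop-2-enethioate
Conditions: EtSH (1.2 equiv), EDC·HCl, DMAP (cat.), CH2Cl2, 0 °C
Reagents that add atoms: ethanethiol, CCS
Why: Carbodiimide-mediated thioesterification; the thiol is acylated far faster than the hindered tertiary C3 hydroxyl, and low temperature with little base disfavours thiol conjugate addition to the β-aryl acrylate.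

Step 13
Reactants: 19 4-bromoresorcinol
Product: 20 1-bromo-2,4-bis(TBSO)benzene
Conditions: TBSCl (2.4 equiv), imidazole, DMF, rt
Reagents that add atoms: tert-butyldimethylsilyl chloride, CC(C)(C)[Si](C)(C)Cl
Why: Routine silylation of both phenols.

Step 14
Reactants: 20 1-bromo-2,4-bis(TBSO)benzene
Product: 23 [2,4-bis(TBSO)phenyl]boronic acid, via aryllithium 21 (not isolated), via lithium aryltriisopropoxyborate 22 (not isolated)
Conditions: B(Oi-Pr)3 present from the start, n-BuLi added at −78 °C, THF/toluene; aq. NH4Cl, 0 °C
Reagents that add atoms: triisopropyl borate, CC(C)OB(OC(C)C)OC(C)C; water, O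
Why: Bromine–lithium exchange with in situ borate capture, then hydrolysis of the ate complex; trapping the aryllithium as it forms leaves no time for the ortho silyl group to migrate from oxygen to carbon.

Step 15
Reactants: 18 S-ethyl (E)-3-[(2S,3S)-3-[2,4-bis(TBSO)benzoyl]-3-hydroxy-2-[4-(TBSO)phenyl]-2,3-dihydrobenzofuran-5-yl]prop-2-enethioate; 23 [2,4-bis(TBSO)phenyl]boronic acid
Product: 24 (E)-1-[2,4-bis(TBSO)phenyl]-3-[(2S,3S)-3-[2,4-bis(TBSO)benzoyl]-3-hydroxy-2-[4-(TBSO)phenyl]-2,3-dihydrobenzofuran-5-yl]prop-2-en-1-one
Conditions: Pd2(dba)3 (2.5 mol%), P(2-furyl)3 (15 mol%), copper thiophene-2-carboxylate (CuTC, 1.6 equiv), THF, 50 °C, Ar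
Reagents that add atoms: none
Why: Liebeskind–Srogl ketone synthesis; zerovalent palladium inserts into the C–S bond and the copper carboxylate activates both sulfur and boron, so no base is needed and the ketone, the tertiary alcohol and both stereocentres are untouched.

Step 16
Reactants: 24 (E)-1-[2,4-bis(TBSO)phenyl]-3-[(2S,3S)-3-[2,4-bis(TBSO)benzoyl]-3-hydroxy-2-[4-(TBSO)phenyl]-2,3-dihydrobenzofuran-5-yl]prop-2-en-1-one
Product: 25 (E)-3-[(2S,3S)-3-(2,4-dihydroxybenzoyl)-3-hydroxy-2-(4-hydroxyphenyl)-2,3-dihydrobenzofuran-5-yl]-1-(2,4-dihydroxyphenyl)prop-2-en-1-one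
Conditions: KHF2, MeOH/THF, rt, dim light
Reagents that add atoms: none
Why: Fluoride-driven cleavage of the five aryl Si–O bonds by a weakly acidic HF source; the phenols are released in neutral form, so phenoxide-driven opening of ring C, flavanone closure, α-ketol shift and acid-driven dehydration to the benzofuran are all avoided and no stereocentre is touched.

## Compound list

1 | 2,4-dihydroxybenzaldehyde | O=Cc1ccc(O)cc1O | starting material
2 | 2,4-bis(tert-butyldimethylsilyloxy)benzaldehyde | O=Cc1ccc(O[Si](C)(C)C(C)(C)C)cc1O[Si](C)(C)C(C)(C)C | intermediate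
3 | 1-(2,2-dibromovinyl)-2,4-bis(tert-butyldimethylsilyloxy)benzene | BrC(Br)=Cc1ccc(O[Si](C)(C)C(C)(C)C)cc1O[Si](C)(C)C(C)(C)C | intermediate
4 | lithium [2,4-bis(tert-butyldimethylsilyloxy)phenyl]acetylide | [Li]C#Cc1ccc(O[Si](C)(C)C(C)(C)C)cc1O[Si](C)(C)C(C)(C)C | intermediate
5 | 1-ethynyl-2,4-bis(tert-butyldimethylsilyloxy)benzene | C#Cc1ccc(O[Si](C)(C)C(C)(C)C)cc1O[Si](C)(C)C(C)(C)C | intermediate
6 | 4-hydroxybenzaldehyde | O=Cc1ccc(O)cc1 | starting material
7 | 4-(tert-butyldimethylsilyloxy)benzaldehyde | O=Cc1ccc(O[Si](C)(C)C(C)(C)C)cc1 | intermediate
8 | [4-(tert-butyldimethylsilyloxy)phenyl]methanol | OCc1ccc(O[Si](C)(C)C(C)(C)C)cc1 | intermediate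
9 | 4-bromo-2-iodophenol | Oc1ccc(Br)cc1I | starting material
10 | 4-bromo-1-{[4-(tert-butyldimethylsilyloxy)benzyl]oxy}-2-iodobenzene | Brc1ccc(OCc2ccc(O[Si](C)(C)C(C)(C)C)cc2)c(I)c1 | intermediate
11 | 4-bromo-2-{[2,4-bis(tert-butyldimethylsilyloxy)phenyl]ethynyl}-1-{[4-(tert-butyldimethylsilyloxy)benzyl]oxy}benzene | Brc1ccc(OCc2ccc(O[Si](C)(C)C(C)(C)C)cc2)c(c1)C#Cc1ccc(O[Si](C)(C)C(C)(C)C)cc1O[Si](C)(C)C(C)(C)C | intermediate
12 | 1-(5-bromo-2-{[4-(tert-butyldimethylsilyloxy)benzyl]oxy}phenyl)-2-[2,4-bis(tert-butyldimethylsilyloxy)phenyl]ethane-1,2-dione | Brc1ccc(OCc2ccc(O[Si](C)(C)C(C)(C)C)cc2)c(c1)C(=O)C(=O)c1ccc(O[Si](C)(C)C(C)(C)C)cc1O[Si](C)(C)C(C)(C)C | intermediate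
13 | acrylic acid | C=CC(=O)O | starting material
14 | (E)-3-[3-{2-[2,4-bis(tert-butyldimethylsilyloxy)phenyl]-2-oxoacetyl}-4-{[4-(tert-butyldimethylsilyloxy)benzyl]oxy}phenyl]acrylic acid | OC(=O)/C=C/c1ccc(OCc2ccc(O[Si](C)(C)C(C)(C)C)cc2)c(c1)C(=O)C(=O)c1ccc(O[Si](C)(C)C(C)(C)C)cc1O[Si](C)(C)C(C)(C)C | intermediate
15 | 1-phenylethylammonium salt of 14 (one enantiomer; the structures do not show the hand of the amine or its cation) | CC([NH3+])c1ccccc1.[O-]C(=O)/C=C/c1ccc(OCc2ccc(O[Si](C)(C)C(C)(C)C)cc2)c(c1)C(=O)C(=O)c1ccc(O[Si](C)(C)C(C)(C)C)cc1O[Si](C)(C)C(C)(C)C | intermediate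
16 | 1-phenylethylammonium (E)-3-[(2S,3S)-3-[2,4-bis(tert-butyldimethylsilyloxy)benzoyl]-3-hydroxy-2-[4-(tert-butyldimethylsilyloxy)phenyl]-2,3-dihydrobenzofuran-5-yl]acrylate | CC([NH3+])c1ccccc1.[O-]C(=O)/C=C/c1ccc2c(c1)[C@@](O)(C(=O)c1ccc(O[Si](C)(C)C(C)(C)C)cc1O[Si](C)(C)C(C)(C)C)[C@H](c1ccc(O[Si](C)(C)C(C)(C)C)cc1)O2 | intermediate
17 | (E)-3-[(2S,3S)-3-[2,4-bis(tert-butyldimethylsilyloxy)benzoyl]-3-hydroxy-2-[4-(tert-butyldimethylsilyloxy)phenyl]-2,3-dihydrobenzofuran-5-yl]acrylic acid | OC(=O)/C=C/c1ccc2c(c1)[C@@](O)(C(=O)c1ccc(O[Si](C)(C)C(C)(C)C)cc1O[Si](C)(C)C(C)(C)C)[C@H](c1ccc(O[Si](C)(C)C(C)(C)C)cc1)O2 | intermediate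
18 | S-ethyl (E)-3-[(2S,3S)-3-[2,4-bis(tert-butyldimethylsilyloxy)benzoyl]-3-hydroxy-2-[4-(tert-butyldimethylsilyloxy)phenyl]-2,3-dihydrobenzofuran-5-yl]prop-2-enethioate | CCSC(=O)/C=C/c1ccc2c(c1)[C@@](O)(C(=O)c1ccc(O[Si](C)(C)C(C)(C)C)cc1O[Si](C)(C)C(C)(C)C)[C@H](c1ccc(O[Si](C)(C)C(C)(C)C)cc1)O2 | intermediate
19 | 4-bromoresorcinol (4-bromobenzene-1,3-diol) | Oc1ccc(Br)c(O)c1 | starting material
20 | 1-bromo-2,4-bis(tert-butyldimethylsilyloxy)benzene | Brc1ccc(O[Si](C)(C)C(C)(C)C)cc1O[Si](C)(C)C(C)(C)C | intermediate
21 | [2,4-bis(tert-butyldimethylsilyloxy)phenyl]lithium | [Li]c1ccc(O[Si](C)(C)C(C)(C)C)cc1O[Si](C)(C)C(C)(C)C | intermediate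
22 | lithium [2,4-bis(tert-butyldimethylsilyloxy)phenyl]triisopropoxyborate | [Li+].CC(C)O[B-](OC(C)C)(OC(C)C)c1ccc(O[Si](C)(C)C(C)(C)C)cc1O[Si](C)(C)C(C)(C)C | intermediate
23 | [2,4-bis(tert-butyldimethylsilyloxy)phenyl]boronic acid | OB(O)c1ccc(O[Si](C)(C)C(C)(C)C)cc1O[Si](C)(C)C(C)(C)C | intermediate
24 | (E)-1-[2,4-bis(tert-butyldimethylsilyloxy)phenyl]-3-[(2S,3S)-3-[2,4-bis(tert-butyldimethylsilyloxy)benzoyl]-3-hydroxy-2-[4-(tert-butyldimethylsilyloxy)phenyl]-2,3-dihydrobenzofuran-5-yl]prop-2-en-1-one | O=C(/C=C/c1ccc2c(c1)[C@@](O)(C(=O)c1ccc(O[Si](C)(C)C(C)(C)C)cc1O[Si](C)(C)C(C)(C)C)[C@H](c1ccc(O[Si](C)(C)C(C)(C)C)cc1)O2)c1ccc(O[Si](C)(C)C(C)(C)C)cc1O[Si](C)(C)C(C)(C)C | intermediate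
25 | (E)-3-[(2S,3S)-3-(2,4-dihydroxybenzoyl)-3-hydroxy-2-(4-hydroxyphenyl)-2,3-dihydrobenzofuran-5-yl]-1-(2,4-dihydroxyphenyl)prop-2-en-1-one | O=C(/C=C/c1ccc2c(c1)[C@@](O)(C(=O)c1ccc(O)cc1O)[C@H](c1ccc(O)cc1)O2)c1ccc(O)cc1O | target

## Step count and least certain steps

Total step count: 16. Longest linear sequence: 11 steps (steps 1, 2, 3, 7, 8, 9, 10, 11, 12, 15, 16).

**Step 11 (key step, proposed new method).** The most likely failure is loss of lattice control. The three silyl groups may keep salt 15 from forming ordered crystals, the crystal may pack with both benzylic hydrogens out of reach of the carbonyl oxygen, or it may soften as product accumulates. The reaction would then stall or continue in a disordered phase with eroded enantioselectivity. Fallback with known chemistry: from 14, irradiation at 420 nm in degassed benzene, the established solution Norrish–Yang cyclisation of ortho-benzyloxyaryl ketones, should give the cis-configured acid as the racemate, racemic (E)-3-[(2S*,3S*)-3-[2,4-bis(TBSO)benzoyl]-3-hydroxy-2-[4-(TBSO)phenyl]-2,3-dihydrobenzofuran-5-yl]acrylic acid F1. F1 is resolved on a chiral stationary phase, or by fractional crystallisation with 1-phenylethylamine (enantiomer giving the wanted (2S,3S)-acid, whose salt is 16) followed by acidification. The route is rejoined at 17.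

**Step 9.** The most likely failure is breakdown of the 1,2-dione or loss of silyl groups during long heating with amine and ammonium acrylate, because oxidative addition to an aryl bromide para to an ether oxygen is slow. Fallback: from 11, the Heck reaction with 13 is run before the dione exists and gives (E)-3-[3-{[2,4-bis(TBSO)phenyl]ethynyl}-4-{[4-(TBSO)benzyl]oxy}phenyl]acrylic acid F2. The alkyne of F2 is then oxidised with PdCl2 in DMSO at 100–120 °C, an oxidant that leaves an electron-poor alkene alone, and the route is rejoined at 14. This order is second choice because divalent palladium is a π-acid and can draw the ortho oxygens into benzofuran formation.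

**Step 15.** The most likely failure is protodeboronation of 23 outrunning a slow transmetalation, since the boronic acid is electron-rich and flanked by a bulky silyl ether. Fallback by Fukuyama ketone synthesis: from 18; aryllithium 21 (from 20 with n-BuLi at −78 °C, no borate) is transmetalated with ZnCl2 to [2,4-bis(TBSO)phenyl]zinc chloride F3, which is coupled with 18 under PdCl2(PPh3)2 catalysis in THF/toluene at rt. Arylzinc halides do not add to the ketone. The route is rejoined at 24.

**Step 8.** The most likely failure is over-oxidation: cleavage of the new dione C–C bond to two benzoic acids, or attack at the benzylic ether CH2, if the lipophilic substrate reacts slowly in the aqueous medium. Fallback without alkyne oxidation, from 10 and 21: iodine–magnesium exchange on 10 (i-PrMgCl·LiCl, THF, −40 °C, bromide untouched) gives (5-bromo-2-{[4-(TBSO)benzyl]oxy}phenyl)magnesium chloride F4. Addition of F4 to 1,4-dimethylpiperazine-2,3-dione gives the mono-adduct chloromagnesium 2-(5-bromo-2-{[4-(TBSO)benzyl]oxy}phenyl)-1,4-dimethyl-3-oxopiperazin-2-olate F5, whose tetrahedral centre protects the first carbonyl. Aryllithium 21 then adds to the remaining amide carbonyl to give the bis-adduct, the mixed lithium/chloromagnesium 2,3-diaryl-1,4-dimethylpiperazine-2,3-diolate F6. Cold 1 M HCl releases the dione, and the route is rejoined at 12.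

**Step 14.** The most likely failure is anionic migration of the ortho silyl group from oxygen to carbon in 21 (retro-Brook shift) before boron capture. Fallback: from 20 by Miyaura borylation (B2pin2, PdCl2(dppf), KOAc, dioxane, 80 °C) to 2-[2,4-bis(TBSO)phenyl]-4,4,5,5-tetramethyl-1,3,2-dioxaborolane F7, then NaIO4/NH4OAc in aqueous acetone. The route is rejoined at 23.

## Further compounds

F1 | step 11 | racemic (E)-3-[(2S*,3S*)-3-[2,4-bis(tert-butyldimethylsilyloxy)benzoyl]-3-hydroxy-2-[4-(tert-butyldimethylsilyloxy)phenyl]-2,3-dihydrobenzofuran-5-yl]acrylic acid (both enantiomers shown) | OC(=O)/C=C/c1ccc2c(c1)[C@@](O)(C(=O)c1ccc(O[Si](C)(C)C(C)(C)C)cc1O[Si](C)(C)C(C)(C)C)[C@H](c1ccc(O[Si](C)(C)C(C)(C)C)cc1)O2.OC(=O)/C=C/c1ccc2c(c1)[C@](O)(C(=O)c1ccc(O[Si](C)(C)C(C)(C)C)cc1O[Si](C)(C)C(C)(C)C)[C@@H](c1ccc(O[Si](C)(C)C(C)(C)C)cc1)O2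
F2 | step 9 | (E)-3-[3-{[2,4-bis(tert-butyldimethylsilyloxy)phenyl]ethynyl}-4-{[4-(tert-butyldimethylsilyloxy)benzyl]oxy}phenyl]acrylic acid | OC(=O)/C=C/c1ccc(OCc2ccc(O[Si](C)(C)C(C)(C)C)cc2)c(c1)C#Cc1ccc(O[Si](C)(C)C(C)(C)C)cc1O[Si](C)(C)C(C)(C)C
F3 | step 15 | [2,4-bis(tert-butyldimethylsilyloxy)phenyl]zinc chloride | Cl[Zn]c1ccc(O[Si](C)(C)C(C)(C)C)cc1O[Si](C)(C)C(C)(C)C
F4 | step 8 | (5-bromo-2-{[4-(tert-butyldimethylsilyloxy)benzyl]oxy}phenyl)magnesium chloride | Cl[Mg]c1cc(Br)ccc1OCc1ccc(O[Si](C)(C)C(C)(C)C)cc1
F5 | step 8 | chloromagnesium 2-(5-bromo-2-{[4-(tert-butyldimethylsilyloxy)benzyl]oxy}phenyl)-1,4-dimethyl-3-oxopiperazin-2-olate (racemic) | CN1CCN(C)C(O[Mg]Cl)(c2cc(Br)ccc2OCc2ccc(O[Si](C)(C)C(C)(C)C)cc2)C1=O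
F6 | step 8 | lithium chloromagnesium 2-(5-bromo-2-{[4-(tert-butyldimethylsilyloxy)benzyl]oxy}phenyl)-3-[2,4-bis(tert-butyldimethylsilyloxy)phenyl]-1,4-dimethylpiperazine-2,3-diolate (mixture of diastereomers) | CN1CCN(C)C(O[Mg]Cl)(c2cc(Br)ccc2OCc2ccc(O[Si](C)(C)C(C)(C)C)cc2)C1(O[Li])c1ccc(O[Si](C)(C)C(C)(C)C)cc1O[Si](C)(C)C(C)(C)C
F7 | step 14 | 2-[2,4-bis(tert-butyldimethylsilyloxy)phenyl]-4,4,5,5-tetramethyl-1,3,2-dioxaborolane | CC1(C)OB(OC1(C)C)c1ccc(O[Si](C)(C)C(C)(C)C)cc1O[Si](C)(C)C(C)(C)C
A1 | alternative 1 | (2R,5R)-2-tert-butyl-5-(5-cyano-2-fluorophenyl)-1,3-dioxolan-4-one (cis) | N#Cc1ccc(F)c(c1)[C@@H](O1)C(=O)O[C@@H]1C(C)(C)C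
A2 | alternative 1 | 4-(methoxymethoxy)benzaldehyde | O=Cc1ccc(OCOC)cc1
A3 | alternative 1 | (2R,4S,2'S)-2-tert-butyl-2'-[4-(methoxymethoxy)phenyl]-5-oxo-2'H-spiro[1,3-dioxolane-4,3'-benzofuran]-5'-carbonitrile (tert-butyl trans to C2', dioxolanone ring oxygen cis to the 2'-aryl group) | N#Cc1ccc2c(c1)[C@@](O1)(C(=O)O[C@@H]1C(C)(C)C)[C@H](c1ccc(OCOC)cc1)O2
A4 | alternative 2 | (E)-1-[2,4-bis(methoxymethoxy)phenyl]-3-(4-hydroxyphenyl)prop-2-en-1-one | O=C(/C=C/c1ccc(O)cc1)c1ccc(OCOC)cc1OCOC
A5 | alternative 2 | (E)-1-[2,4-bis(methoxymethoxy)phenyl]-3-[(2R,3R)-3-[2,4-bis(methoxymethoxy)benzoyl]-2-(4-hydroxyphenyl)-2,3-dihydrobenzofuran-5-yl]prop-2-en-1-one (trans; one enantiomer of the racemate drawn) | O=C(/C=C/c1ccc2c(c1)[C@@H](C(=O)c1ccc(OCOC)cc1OCOC)[C@H](c1ccc(O)cc1)O2)c1ccc(OCOC)cc1OCOC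
A6 | alternative 3 | (2S)-1-{2-[2,4-bis(methoxymethoxy)phenyl]-1,3-dithian-2-yl}-2-hydroxy-2-[4-(methoxymethoxy)phenyl]ethan-1-one | O[C@@H](c1ccc(OCOC)cc1)C(=O)C1(SCCCS1)c1ccc(OCOC)cc1OCOC
A7 | alternative 3 | (5-cyano-2-fluorophenyl)magnesium chloride | N#Cc1ccc(F)c([Mg]Cl)c1
A8 | alternative 3 | (2S,3S)-3-{2-[2,4-bis(methoxymethoxy)phenyl]-1,3-dithian-2-yl}-3-hydroxy-2-[4-(methoxymethoxy)phenyl]-2,3-dihydrobenzofuran-5-carbonitrile | N#Cc1ccc2c(c1)[C@@](O)(C1(SCCCS1)c1ccc(OCOC)cc1OCOC)[C@H](c1ccc(OCOC)cc1)O2
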